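## Retrosynthetic overview

1. Last step, H2 over Pd: syn addition of H2 to an (E)-C3=C3' alkene (a 3,3'-bichromanylidene-2,2'-dione), on the face opposite both C4/C4' aryl groups, sets C3 and C3' (3,4-cis in both lactones) and removes eight benzyl ethers.
2. The alkene comes from the 3,4-trans/3',4'-trans bis-lactone by oxidation of its bis-enolate. C3 and C3' therefore act first only as relay centres for C4 and C4'.
3. Key disconnection: C4a–C4 and C4a'–C4' (Friedel–Crafts, closing lactone rings C and C' together) and, in the same flask, C3–C4 and C3'–C4' (double asymmetric Mukaiyama aldol). This leads back to the acyclic bis(ketene silyl acetal) of a mixed diaryl succinate plus two molecules of 4-(benzyloxy)benzaldehyde.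
4. Enabling feature: C4 and C4' are benzylic carbons para to the oxygen of rings B and B' (latent para-quinone-methide cations). Each lies, through the O1–C2 (O1'–C2') ester link, within six-ring reach of C4a (C4a'), the free ring carbon ortho to the ester oxygen and ortho/para to further oxygens of ring A (phloroglucinol type) and ring A' (pentaoxygenated). The C3–C3' succinate axis makes the two halves pseudo-C2-related.
5. The mixed diester comes from succinic anhydride and 3,5-bis(benzyloxy)phenol, then 2,3,4,5-tetrakis(benzyloxy)phenol (five steps from 2,3,4-trihydroxybenzaldehyde). Rings C and C' are the only rings formed, both in the key step.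

Key step: step 9

Remark on locants: chroman-2-one numbering is used. Unprimed locants are the 5,7-dioxygenated half (rings A, C, B) and primed locants the 5',6',7',8'-tetraoxygenated half (rings A', C', B').

Assumption 1: 2,3,4-trihydroxybenzaldehyde, succinic anhydride, 3,5-bis(benzyloxy)phenol and 4-(benzyloxy)benzaldehyde are taken as commercial.

Assumption 2: for this acyloxyborane catalyst class the natural (2R,3R)-tartrate ligand is taken to direct attack to the re face of aromatic aldehydes (R carbinol), so the (2S,3S) ligand is specified for the S carbinols of the aldol adduct; should the bis(ketene acetal) respond in the opposite sense, the antipodal ligand is used.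

## Route

Step 1
Reactants: 1 2,3,4-trihydroxybenzaldehyde
Product: 2 2,3,4-tris(benzyloxy)benzaldehyde
Conditions: BnBr (3.5 equiv), K2CO3, DMF, 60 °C
Reagents that add atoms: benzyl bromide, BrCc1ccccc1
Why: Williamson etherification of all three phenols, with excess halide and warming to overcome the hydrogen-bonded 2-OH; no stereocentre is involved.

Step 2
Reactants: 2 2,3,4-tris(benzyloxy)benzaldehyde
Product: 4 2,3,4-tris(benzyloxy)phenol, via aryl formate 3 (not isolated)
Conditions: mCPBA, CH2Cl2, 0 °C to rt; then K2CO3 (cat.), MeOH, rt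
Reagents that add atoms: mCPBA, OOC(=O)c1cccc(Cl)c1
Why: Baeyer–Villiger oxidation of an electron-rich benzaldehyde proceeds by aryl migration to the formate, which catalytic methanolysis cleaves without touching the benzyl ethers.

Step 3
Reactants: 4 2,3,4-tris(benzyloxy)phenol
Product: 5 1,2,3,4-tetrakis(benzyloxy)benzene
Conditions: BnBr (1.2 equiv), K2CO3, DMF, 50 °C
Reagents that add atoms: benzyl bromide, BrCc1ccccc1
Why: Williamson etherification makes the arene symmetric, so its two remaining C–H positions are equivalent for the next step.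

Step 4
Reactants: 5 1,2,3,4-tetrakis(benzyloxy)benzene
Product: 7 2,3,4,5-tetrakis(benzyloxy)benzaldehyde, via aryl iminium chloride 6 (not isolated)
Conditions: POCl3, DMF, 0 to 70 °C; then ice–water
Reagents that add atoms: N,N-dimethylformamide, CN(C)C=O; water, O
Why: Vilsmeier–Haack formylation attacks one of the two equivalent free positions (ortho and para to alkoxy groups), as known for 1,2,3,4-tetraalkoxybenzenes, and the first formyl group deactivates the ring against a second attack.

Step 5
Reactants: 7 2,3,4,5-tetrakis(benzyloxy)benzaldehyde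
Product: 9 2,3,4,5-tetrakis(benzyloxy)phenol, via aryl formate 8 (not isolated)
Conditions: mCPBA, CH2Cl2, 0 °C to rt; then K2CO3 (cat.), MeOH, rt
Reagents that add atoms: mCPBA, OOC(=O)c1cccc(Cl)c1
Why: a second Baeyer–Villiger oxidation and methanolysis turns the formyl carbon into the fifth oxygen and leaves the free OH next to the only ring C–H, the pattern needed for ring A'.

Step 6
Reactants: 10 succinic anhydride; 11 3,5-bis(benzyloxy)phenol
Product: 12 4-[3,5-bis(benzyloxy)phenoxy]-4-oxobutanoic acid
Conditions: DMAP (cat.), toluene, 80 °C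
Reagents that add atoms: none
Why: DMAP-catalysed acylative opening of the cyclic anhydride stops at the mono-aryl ester because the free acid formed is not an acyl donor.

Step 7
Reactants: 12 4-[3,5-bis(benzyloxy)phenoxy]-4-oxobutanoic acid; 9 2,3,4,5-tetrakis(benzyloxy)phenol
Product: 13 3,5-bis(benzyloxy)phenyl 2,3,4,5-tetrakis(benzyloxy)phenyl butanedioate
Conditions: EDC·HCl (1.2 equiv), CH2Cl2, 0 °C; then 9, DMAP (cat.), 0 °C to rt
Reagents that add atoms: none
Why: Steglich-type carbodiimide esterification, in which the acid is activated at 0 °C before DMAP and the phenol are added so that coupling outruns reversion of the aryl hydrogen succinate to the anhydride and scrambling of the two aryl groups.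

Step 8
Reactants: 13 3,5-bis(benzyloxy)phenyl 2,3,4,5-tetrakis(benzyloxy)phenyl butanedioate
Product: 14 (1E,3E)-1-[3,5-bis(benzyloxy)phenoxy]-4-[2,3,4,5-tetrakis(benzyloxy)phenoxy]-1,4-bis(trimethylsilyloxy)buta-1,3-diene
Conditions: LiN(iPr)2 (2.3 equiv), Me3SiCl (5 equiv, present from the start), THF, −78 °C; pentane, filtration, evaporation, used crude
Reagents that add atoms: chlorotrimethylsilane, C[Si](C)(C)Cl
Why: double kinetic enolisation with in situ silyl trapping, as established for dialkyl succinates, captures each aryl-ester enolate before ketene extrusion or Claisen condensation; the geometry shown is that expected for LiN(iPr)2 in THF and has no consequence for the next step.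

Step 9
Reactants: 14 bis(ketene silyl acetal) of the mixed diaryl succinate; 15 4-(benzyloxy)benzaldehyde (2.1 equiv)
Product: 17 (3R,3'R,4R,4'R)-octa-O-benzyl 3,4-trans-3',4'-trans-bis-lactone, via bis-silyl double aldol adduct 16 (not isolated)
Conditions: acyloxyborane made in situ from (2S,3S)-2-O-(2,6-diisopropoxybenzoyl)tartaric acid and BH3·THF (0.4 equiv), EtCN, −78 °C; then dilution with CH2Cl2, Me3SiOTf (0.3 equiv), −78 to −20 °C
Reagents that add atoms: none
Why: Proposed new method: the chiral acyloxyborane activates 15 for a two-directional Mukaiyama aldol with both nucleophilic carbons of 14 (silyl transfer gives 16), and Me3SiOTf then ionises the two para-benzyloxybenzylic C–OSiMe3 bonds to O-benzylated para-quinone-methide cations that are captured by the ester-tethered arenes with loss of a ring proton, a laboratory copy of the presumed attack of phloroglucinol-type carbons on an 8,8'-coupled bis(quinone methide). Closest known reaction types are the syn-selective, geometry-independent acyloxyborane aldol of aryl-ester ketene silyl acetals with aromatic aldehydes, the Lewis-acid Friedel–Crafts cyclisation of benzylic ethers, and the acid cyclisation of aryl cinnamates to 4-aryl-3,4-dihydrocoumarins; new is their two-fold, one-flask use on a succinate bis(ketene acetal). Rings C and C' each close 6-exo-trig at the cationic carbon (C4a to C4, C4a' to C4'), the arene reacting at the carbon ortho to the ester oxygen. C3 and C3' (and the transient carbinol centres) are set by the catalyst through the aldehyde face and the syn open transition state, and because both ends obey the same catalyst most errors should end in separable pseudo-meso diastereomers rather than in the enantiomer. C4 and C4' are set by C3 and C3': in each planar cation C3–H eclipses the aryl plane to avoid allylic 1,3-strain, the tether can reach only the face bearing C2 while the C3' branch (whose C2' carbonyl can cap that side) covers the other, so aryl and C3 substituent become trans, (3R,4R) and (3'R,4'R), whatever the carbinol configuration. The step needs cyclisation to beat loss of H3, cross closure and intermolecular alkylation, which is secured by the oxygen pattern that makes C4a and C4a' the most nucleophilic reachable carbons (two equivalent sites in ring A, one single free site in ring A', six- versus seven-membered closure, ortho carbons of rings B and B' meta to oxygen) together with low temperature and dilution.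

Step 10
Reactants: 17 (3R,3'R,4R,4'R)-octa-O-benzyl 3,4-trans-3',4'-trans-bis-lactone
Product: 19 (3E,4R,4'R)-octa-O-benzyl 3,3'-bichromanylidene-2,2'-dione, via dilithium bis-enolate 18 (not isolated)
Conditions: LiN(iPr)2 (2.2 equiv), THF, −78 to −40 °C; then I2 (1.2 equiv), THF, −78 °C
Reagents that add atoms: none
Why: two-fold deprotonation gives the succinate-type dienediolate, whose two-electron oxidation by iodine (α-iodination, then expulsion of iodide by the neighbouring enolate) is a known way from succinates to tetrasubstituted fumarates; it erases the relay centres C3/C3', leaves C4/C4' untouched, and should favour the E isomer because the Z isomer would press C4 against C4' and align the two carbonyl dipoles.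

Step 11
Reactants: 19 (3E,4R,4'R)-octa-O-benzyl 3,3'-bichromanylidene-2,2'-dione
Product: 20 (3S,3'S,4R,4'R)-5,5',6',7,7',8'-hexahydroxy-4,4'-bis(4-hydroxyphenyl)-[3,3'-bichromane]-2,2'-dione (target)
Conditions: H2 (4 bar), Pd(OH)2/C, THF–EtOAc, rt; work-up under argon
Reagents that add atoms: none
Why: heterogeneous syn-hydrogenation of the electron-poor fumarate-type alkene should occur on the face opposite the two pseudo-axial C4/C4' aryl groups, which lie on the same face in the (4R,4'R)-E-alkene, so both new hydrogens enter trans to the aryl groups and give the 3,4-cis/3',4'-cis (3S,3'S) configuration, while the same catalyst cleaves all eight benzyl ethers under neutral conditions that do not epimerise the lactones.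

## Compound list

1 | 2,3,4-trihydroxybenzaldehyde | O=Cc1ccc(O)c(O)c1O | starting material
2 | 2,3,4-tris(benzyloxy)benzaldehyde | O=Cc1ccc(OCc2ccccc2)c(OCc2ccccc2)c1OCc1ccccc1 | intermediate
3 | 2,3,4-tris(benzyloxy)phenyl formate | O=COc1ccc(OCc2ccccc2)c(OCc2ccccc2)c1OCc1ccccc1 | intermediate
4 | 2,3,4-tris(benzyloxy)phenol | Oc1ccc(OCc2ccccc2)c(OCc2ccccc2)c1OCc1ccccc1 | intermediate
5 | 1,2,3,4-tetrakis(benzyloxy)benzene | c1cc(OCc2ccccc2)c(OCc2ccccc2)c(OCc2ccccc2)c1OCc1ccccc1 | intermediate
6 | N-[2,3,4,5-tetrakis(benzyloxy)benzylidene]-N-methylmethanaminium chloride | C[N+](C)=Cc1cc(OCc2ccccc2)c(OCc2ccccc2)c(OCc2ccccc2)c1OCc1ccccc1.[Cl-] | intermediate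
7 | 2,3,4,5-tetrakis(benzyloxy)benzaldehyde | O=Cc1cc(OCc2ccccc2)c(OCc2ccccc2)c(OCc2ccccc2)c1OCc1ccccc1 | intermediate
8 | 2,3,4,5-tetrakis(benzyloxy)phenyl formate | O=COc1cc(OCc2ccccc2)c(OCc2ccccc2)c(OCc2ccccc2)c1OCc1ccccc1 | intermediate
9 | 2,3,4,5-tetrakis(benzyloxy)phenol | Oc1cc(OCc2ccccc2)c(OCc2ccccc2)c(OCc2ccccc2)c1OCc1ccccc1 | intermediate
10 | succinic anhydride | O=C1CCC(=O)O1 | starting material
11 | 3,5-bis(benzyloxy)phenol | Oc1cc(OCc2ccccc2)cc(OCc2ccccc2)c1 | starting material
12 | 4-[3,5-bis(benzyloxy)phenoxy]-4-oxobutanoic acid | OC(=O)CCC(=O)Oc1cc(OCc2ccccc2)cc(OCc2ccccc2)c1 | intermediate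
13 | 3,5-bis(benzyloxy)phenyl 2,3,4,5-tetrakis(benzyloxy)phenyl butanedioate | O=C(CCC(=O)Oc1cc(OCc2ccccc2)c(OCc2ccccc2)c(OCc2ccccc2)c1OCc1ccccc1)Oc1cc(OCc2ccccc2)cc(OCc2ccccc2)c1 | intermediate
14 | (1E,3E)-1-[3,5-bis(benzyloxy)phenoxy]-4-[2,3,4,5-tetrakis(benzyloxy)phenoxy]-1,4-bis(trimethylsilyloxy)buta-1,3-diene | C[Si](C)(C)O/C(Oc1cc(OCc2ccccc2)cc(OCc2ccccc2)c1)=C/C=C(/O[Si](C)(C)C)Oc1cc(OCc2ccccc2)c(OCc2ccccc2)c(OCc2ccccc2)c1OCc1ccccc1 | intermediate
15 | 4-(benzyloxy)benzaldehyde | O=Cc1ccc(OCc2ccccc2)cc1 | starting material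
16 | 3,5-bis(benzyloxy)phenyl 2,3,4,5-tetrakis(benzyloxy)phenyl (2S,3S)-2,3-bis{(S)-[4-(benzyloxy)phenyl](trimethylsilyloxy)methyl}butanedioate | O=C(Oc1cc(OCc2ccccc2)cc(OCc2ccccc2)c1)[C@H]([C@H](O[Si](C)(C)C)c1ccc(OCc2ccccc2)cc1)[C@@H]([C@H](O[Si](C)(C)C)c1ccc(OCc2ccccc2)cc1)C(=O)Oc1cc(OCc2ccccc2)c(OCc2ccccc2)c(OCc2ccccc2)c1OCc1ccccc1 | intermediate
17 | (3R,3'R,4R,4'R)-5,5',6',7,7',8'-hexakis(benzyloxy)-4,4'-bis[4-(benzyloxy)phenyl]-[3,3'-bichromane]-2,2'-dione (both lactones 3,4-trans) | O=C1Oc2cc(OCc3ccccc3)cc(OCc3ccccc3)c2[C@@H](c2ccc(OCc3ccccc3)cc2)[C@@H]1[C@@H]1C(=O)Oc2c(OCc3ccccc3)c(OCc3ccccc3)c(OCc3ccccc3)c(OCc3ccccc3)c2[C@H]1c1ccc(OCc2ccccc2)cc1 | intermediate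
18 | dilithium (4R,4'R)-bis-enolate of 17 | [Li+].[Li+].[O-]C1=C(C2=C([O-])Oc3c(OCc4ccccc4)c(OCc4ccccc4)c(OCc4ccccc4)c(OCc4ccccc4)c3[C@H]2c2ccc(OCc3ccccc3)cc2)[C@H](c2ccc(OCc3ccccc3)cc2)c2c(OCc3ccccc3)cc(OCc3ccccc3)cc2O1 | intermediate
19 | (3E,4R,4'R)-5,5',6',7,7',8'-hexakis(benzyloxy)-4,4'-bis[4-(benzyloxy)phenyl]-3,3'-bichromanylidene-2,2'-dione | O=C1Oc2cc(OCc3ccccc3)cc(OCc3ccccc3)c2[C@@H](c2ccc(OCc3ccccc3)cc2)/C1=C1\C(=O)Oc2c(OCc3ccccc3)c(OCc3ccccc3)c(OCc3ccccc3)c(OCc3ccccc3)c2[C@H]1c1ccc(OCc2ccccc2)cc1 | intermediate
20 | (3S,3'S,4R,4'R)-5,5',6',7,7',8'-hexahydroxy-4,4'-bis(4-hydroxyphenyl)-[3,3'-bichromane]-2,2'-dione (CNP0064734.1) | O=C1Oc2cc(O)cc(O)c2[C@@H](c2ccc(O)cc2)[C@H]1[C@H]1C(=O)Oc2c(O)c(O)c(O)c(O)c2[C@H]1c1ccc(O)cc1 | target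

## Step count and risks

Total step count: 11.

Longest linear sequence: 10 steps (steps 1–5, then 7–11).

Steps most likely to fail:

**1. Step 9 (new method).**
- What may go wrong:
  - mismatched double stereodifferentiation in the second aldol, eroding control at C3/C3';
  - loss of H3 after ionisation;
  - intermolecular alkylation at the para carbon of ring A.
- Fallback, known chemistry only, from 14 and 15. Catalytic Sc(OTf)3 (achiral) promotes the double Mukaiyama aldol to the bis-silyl double aldol adduct as a stereoisomer mixture F1. This is ionised with Me3SiOTf as in the main route.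
- The ring closure is trans-selective whatever the origin of C3. Chromatography and crystallisation should therefore deliver the racemic pseudo-C2 trans,trans-bis-lactone, that is 17 together with its mirror image, the (3S,3'S,4S,4'S)-bis-lactone F2.
- The two are separated by preparative chromatography on a chiral stationary phase. The route is rejoined at 17.

**2. Step 10.**
- What may go wrong:
  - sluggish second deprotonation, because H3 is pseudo-equatorial in the diaxial conformer;
  - opening of the aryl-lactone enolate to ketene and phenoxide;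
  - base-induced migration of the new double bond into the lactone ring, with loss of C4 configuration.
- Fallback from 17, avoiding strong base. Soft enolisation with Me3SiOTf/Et3N (CH2Cl2, 0 °C) gives the bis(ketene silyl acetal) of 17 F3.
- F3 is oxidised with I2 at −78 °C, the halogen oxidation known for 2,5-bis(silyloxy)furans to maleic anhydrides. The route is rejoined at 19.

**3. Step 11.**
- What may go wrong:
  - stalled saturation of the tetrasubstituted alkene;
  - palladium-hydride migration of the double bond into ring C or C';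
  - insufficient facial discrimination.
- Fallback from 18, generated from 17 as in step 10. C3/C3' are set by protonation instead of hydrogenation. Inverse addition of 18 into cold AcOH/THF (−78 °C) protonates each enolate carbon kinetically, opposite its neighbouring pseudo-axial aryl group, to give the (3S,3'S,4R,4'R)-cis,cis-octabenzyl ether F4.
- Plain hydrogenolysis of F4 (H2, Pd/C, THF–EtOAc) rejoins the route at 20.

## Further compounds

F1 | step 9 | 3,5-bis(benzyloxy)phenyl 2,3,4,5-tetrakis(benzyloxy)phenyl 2,3-bis{[4-(benzyloxy)phenyl](trimethylsilyloxy)methyl}butanedioate, mixture of stereoisomers | O=C(Oc1cc(OCc2ccccc2)cc(OCc2ccccc2)c1)C(C(O[Si](C)(C)C)c1ccc(OCc2ccccc2)cc1)C(C(O[Si](C)(C)C)c1ccc(OCc2ccccc2)cc1)C(=O)Oc1cc(OCc2ccccc2)c(OCc2ccccc2)c(OCc2ccccc2)c1OCc1ccccc1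
F2 | step 9 | (3S,3'S,4S,4'S)-5,5',6',7,7',8'-hexakis(benzyloxy)-4,4'-bis[4-(benzyloxy)phenyl]-[3,3'-bichromane]-2,2'-dione (mirror image of 17) | O=C1Oc2cc(OCc3ccccc3)cc(OCc3ccccc3)c2[C@H](c2ccc(OCc3ccccc3)cc2)[C@H]1[C@H]1C(=O)Oc2c(OCc3ccccc3)c(OCc3ccccc3)c(OCc3ccccc3)c(OCc3ccccc3)c2[C@@H]1c1ccc(OCc2ccccc2)cc1
F3 | step 10 | (4R,4'R)-2,2'-bis(trimethylsilyloxy)-4H,4'H-3,3'-bichromene, octa-O-benzyl (bis(ketene silyl acetal) of 17) | C[Si](C)(C)OC1=C(C2=C(O[Si](C)(C)C)Oc3c(OCc4ccccc4)c(OCc4ccccc4)c(OCc4ccccc4)c(OCc4ccccc4)c3[C@H]2c2ccc(OCc3ccccc3)cc2)[C@H](c2ccc(OCc3ccccc3)cc2)c2c(OCc3ccccc3)cc(OCc3ccccc3)cc2O1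
F4 | step 11 | (3S,3'S,4R,4'R)-5,5',6',7,7',8'-hexakis(benzyloxy)-4,4'-bis[4-(benzyloxy)phenyl]-[3,3'-bichromane]-2,2'-dione (both lactones 3,4-cis) | O=C1Oc2cc(OCc3ccccc3)cc(OCc3ccccc3)c2[C@@H](c2ccc(OCc3ccccc3)cc2)[C@H]1[C@H]1C(=O)Oc2c(OCc3ccccc3)c(OCc3ccccc3)c(OCc3ccccc3)c(OCc3ccccc3)c2[C@H]1c1ccc(OCc2ccccc2)cc1
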